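Under the proposed steps one count stays true in any of these flasks: each exchange frees one J, and the step to Q removes one J together with one Z, so

J = Z + 2 G

| flask | X | L | remark | time |
|---|---|---|---|---|
| Monday's | 0.20 M | 0.95 equiv | run made earlier |  |
| Friday's | 0.20 M | 1.9 equiv | run made earlier |  |
| cedar | 0.20 M | 0.950 equiv | one stirred flow tank at steady state, fed with the mixture as stated, mean residence time 20 min |  |
| elm | 0.20 M (fed, over 20.0 min) | 0.950 equiv | a stirred flask in which X is dosed at a steady rate over 20.0 min without added volume, worked up at 20 min | 20 min |
| maple | 0.20 M | 0.950 equiv | a closed flask charged with all of it at once and left for 20 min | 20 min |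
| birch | 0.20 M | 0.950 equiv (fed, over 20.0 min) | a stirred flask in which L is dosed at a steady rate over 20.0 min without added volume, worked up at 20 min | 20 min |

| run | time / min | Z / % | G / % |
|---|---|---|---|
| Monday's | 1.50 | 4.2 | 0.1 |
| Monday's | 3.00 | 8.1 | 0.7 |
| Monday's | 6.00 | 13.5 | 0.6 |
| Monday's | 10.0 | 18.8 | 2.2 |
| Monday's | 20.0 | 22.6 | 4.4 |
| Friday's | 1.33 | 8.4 | 0.1 |
| Friday's | 2.50 | 13.6 | 0.7 |
| Friday's | 4.00 | 18.7 | 1.4 |
| Friday's | 5.00 | 21.2 | 2.6 |
| Friday's | 6.00 | 23.5 | 3.1 |

(each reading ± 0.3 percentage points)

- the set-up with the highest share of Z in all that became Z or G or Q, at the outlet or at the end ("none" if the first two lie within 2 percentage points) (cedar / elm / maple / birch / none)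
- share of Z in all that became Z or G or Q, at the outlet or at the end, cedar
- share of Z in all that became Z or G or Q, at the outlet or at the end, elm
- share of Z in all that became Z or G or Q, at the outlet or at the end, maple
- share of Z in all that became Z or G or Q, at the outlet or at the end, birch

- the stated concentrations are those of everything mixed, before any reaction; amounts are the same in each set-up
- steps that have been proposed: X + L <-> J + Z; Z + L <-> J + G; J + Z -> Q; L <-> E
- the feed brings no volume worth counting
- the earlier runs were made in a closed, stirred flask

The share of Z asked for is a selectivity, and two steps spoil it: Z meeting L to give G, and Z meeting J to give Q. By the count above J climbs along with Z, so the step to Q counts Z in both of its partners. So take the loss weight, the product of J and Z standing in the flask at a moment, to which the rate of forming Q is proportional. Monday's last reading, at 20.0 min, gives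

J = 0.0628 M

loss weight = J × Z = 0.002839 M^2

Turn the question round. For maple to match a dosed flask, the loss to Q per unit of Z must not fall when Z is low, and that asks for J to hold up while Z is small. The count ties J to Z instead, and Monday's reading has J at 1.39 times Z. With that ratio held, half the Z carries a quarter of the weight. In elm and birch one partner arrives steadily over 20.0 min, so Z climbs late. I therefore expect both above maple, and cedar, whose contents sit at outlet strength throughout, no better than maple.

The forecast ranks birch first: birch 80%, elm 76%, maple 59%, cedar 51%. In its words: “Dosing shortens exposure, and low L also protects against G.”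

The flasks give birch 81.1%, elm 78.4%, maple 61.1%, cedar 55.0%, so birch leads, as forecast.

    X + L ⇌ J + Z (K = 38.0, k = 0.220 L mol⁻¹ min⁻¹)
    Z + L ⇌ J + G (K = 0.640, k = 0.150 L mol⁻¹ min⁻¹)
    J + Z → Q (k = 0.650 L mol⁻¹ min⁻¹)
    L ⇌ E (K = 0.390, k = 0.870 min⁻¹)

At 10.0 min elm's loss weight is 1.663 × 10⁻⁴ M^2 and maple's is 0.001689 M^2, ten times elm's, and at 20.0 min elm holds Q at 2.43% of the X charged against maple's 9.96%. Now read elm later, at 30 min. Its J and Z then give a loss weight of 0.002653 M^2, close to Monday's reading of 0.00284 M^2. Q in that flask has reached 9.58%, and its share of Z has dropped from 78.4% to 60.5%.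

(Readings and results come from a simulation with constants of no real substance, and the scatter is random.)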